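Its constants are those of an exercise.

One question stands, about one flask:

electrophile 0.050 M; protonated nucleophile 0.100 M; time 1.0 h

    nucleophile + acid set free ⇌ protonated nucleophile, settled at all times (K1 = 18000 L mol⁻¹)
    acid set free + free base ⇌ salt of the base, settled at all times (K2 = 4.0 × 10⁶ L mol⁻¹)
    electrophile + nucleophile ⇌ acid set free + target (K3 = 0.42, k3 = 53 L mol⁻¹ min⁻¹)
    free base + target → over-reaction product (k4 = 16 L mol⁻¹ min⁻¹)

- the concentration of free base at which the part of the electrophile that has reacted at 1.0 h is just 95 %, in M

Work backwards from the wanted state, and take the exchange of electrophile and nucleophile as balanced at the hour. Then 0.0475 M of electrophile has reacted and 0.00250 M is left; as a first pass, set the over-reaction aside and count all that has reacted as target, so 0.42 sets acid set free over nucleophile at about 0.0221. With 18000 L mol⁻¹, the nucleophile balance leaves 0.0103 M of free nucleophile. Count protons: the salt of the base must hold two per electrophile reacted plus that free nucleophile, 0.105 M. Beside it, 4.0 × 10⁶ L mol⁻¹ leaves a pool of free base of 1.16 × 10⁻⁴ M, far smaller than the salt.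

Now compare two times: the lifetime of free base against target, 1.32 min, and the run, 1.0 h. Call their ratio the turnover count, the number of times the over-reaction empties the pool while salt refills it: 45.6. Multiply it by the pool, and the over-reaction costs roughly 0.00527 M of base. Charge the salt plus that loss: 0.111 M.

The forecast gives 0.11 M, starting from "Each electrophile converted costs two base equivalents".

The simulation gives 0.110 M. In that flask, the exchange had half its turnover behind it after 0.158 min, and electrophile used read 96.6 % at 0.250 h. The over-reaction ran on through the hour, with half its turnover done by 0.391 h, while the pool read 0.142 % of the charged free base at 0.100 h. The count of 45.6 puts about 4.79 % of that charge into over-reaction product. Run the same flask for 2 hours, and the part reacted reads 93.2 %.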